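Cupressuflavone is disconnected twice through ring C of each apigenin half, at C4–C4a and at O1–C2, leaving the 8,8'' axis intact. The key step exploits that each ring A is a phloroglucinol ring whose axis carbon (future C8) is flanked by a free hydroxyl (future O1) with a nucleophilic C–H (future C4a) next to it: one acid-free thermal condensation lays the C2–C3–C4 unit of an aroylacetate across O1 and C4a of both rings and closes both pyranone rings. The precursor is 4,4'-dimethoxybiphenyl-2,2',6,6'-tetrol, whose oxygen para to the axis (future O5) is capped as a methyl ether so that only the 8,8'' mode can form.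

Key step: step 4

Remark: the target is written without a descriptor for the 8,8'' axis, so no control of axial configuration is attempted and the biflavone is expected as the racemate.

Step 1
Reactants: 1 5-methoxyresorcinol; 2 chloromethyl methyl ether
Product: 3 1-methoxy-3,5-bis(methoxymethoxy)benzene
Conditions: NaH, DMF, 0 °C; then MOMCl, 0 °C → rt
Reagents that add atoms: chloromethyl methyl ether (2), COCCl
Why: Twofold Williamson-type O-alkylation of the sodium phenoxides by the highly reactive α-chloro ether should install two methoxymethyl acetals, chosen because they are the strongest ortho-directors on the ring and later fall off in dilute acid that leaves the methyl ether untouched.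

Step 2
Reactants: 3 1-methoxy-3,5-bis(methoxymethoxy)benzene (two molecules)
Product: 5 4,4'-dimethoxy-2,2',6,6'-tetrakis(methoxymethoxy)biphenyl, via aryllithium 4 (not isolated)
Conditions: n-BuLi, THF, 0 °C; then anhydrous CuCl2, −78 °C → rt
Reagents that add atoms: none
Why: Directed ortho-metalation should remove the one proton flanked by two chelating methoxymethoxy groups (each of the other two ring protons has only one such neighbour beside a weaker methoxy donor), and oxidative homocoupling of aryllithium 4 through an aryl species of divalent copper, which reductively eliminates the biaryl and leaves CuCl, should join two such carbons into the tetra-ortho-oxygenated axis.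

Step 3
Reactants: 5 4,4'-dimethoxy-2,2',6,6'-tetrakis(methoxymethoxy)biphenyl
Product: 6 4,4'-dimethoxybiphenyl-2,2',6,6'-tetrol
Conditions: HCl (cat.), degassed MeOH, 50 °C, argon
Reagents that add atoms: none
Why: Acid-catalysed acetal methanolysis should free the four phenols while methanol traps the methoxymethyl cation as dimethoxymethane, and dilute HCl at this temperature leaves the aryl methyl ethers intact and is too mild to dehydrate the ortho,ortho'-diol to a dibenzofuran.

Step 4
Reactants: 6 4,4'-dimethoxybiphenyl-2,2',6,6'-tetrol; 7 ethyl 4-methoxybenzoylacetate (two molecules incorporated, about 3 equiv used)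
Product: 10 5,5'',4',4'''-tetra-O-methylcupressuflavone, via aroylketene 8 (not isolated), via bis-diketone 9 (not isolated)
Conditions: 7 (3 equiv), Ph2O, 240–250 °C, argon sweep, EtOH and H2O distilled out
Reagents that add atoms: ethyl 4-methoxybenzoylacetate (7), CCOC(=O)CC(=O)c1ccc(OC)cc1
Why: Above about 200 °C the β-keto ester 7 should shed ethanol to give aroylketene 8 (or hand its acyl group to a phenol oxygen, from which it migrates to carbon), and each phloroglucinol-type ring A is acylated at the C–H lying between the free hydroxyl and the methoxy group, which forms C4–C4a and gives bis-diketone 9. In each half the hydroxyl ortho to the axis then adds to the anisyl ketone carbonyl in a 6-exo-trig closure (O1–C2) and the hemiketal loses water, so each ring C is closed as an aromatic 4-pyranone. The closest known reaction is the Mentzer pyrone synthesis, the acid-free thermal relative of the Simonis chromone synthesis, which converts phloroglucinols and ethyl aroylacetates into 5,7-dioxygenated flavones. No stereocentre is created; the 8,8'' axis becomes stereogenic in this step and should form as the racemate. Three selectivities are needed: 8,8'' over 6-linked closure, secured because the oxygen para to the axis is a methyl ether, so the only hydroxyl beside each acylated carbon is the one next to the axis carbon, and because both C–H sites and both hydroxyls of each ring are equivalent by local symmetry; chromone over coumarin, secured by the absence of a condensing acid; and one annulation per ring, secured by the deactivating vinylogous ester formed in the first closure on that ring and by the limited excess of 7.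

Step 5
Reactants: 10 5,5'',4',4'''-tetra-O-methylcupressuflavone
Product: 11 cupressuflavone
Conditions: BBr3 (excess), CH2Cl2, −78 °C → rt; then MeOH, H2O
Reagents that add atoms: none
Why: In this Lewis-acid ether cleavage BBr3 complexes each methoxy oxygen and bromide removes the methyl group by SN2 attack, the peri-methoxy groups at C5 and C5'' being helped by chelation to the C4 carbonyls and the two anisyl ethers following at room temperature, while the pyranone rings and the axis are inert, so aqueous work-up should release the hexaphenol.

Compound list
1 | 5-methoxyresorcinol (3,5-dihydroxyanisole) | COc1cc(O)cc(O)c1 | starting material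
2 | chloromethyl methyl ether | COCCl | starting material
3 | 1-methoxy-3,5-bis(methoxymethoxy)benzene | COCOc1cc(OC)cc(OCOC)c1 | intermediate
4 | [4-methoxy-2,6-bis(methoxymethoxy)phenyl]lithium (aryllithium) | [Li]c1c(OCOC)cc(OC)cc1OCOC | intermediate
5 | 4,4'-dimethoxy-2,2',6,6'-tetrakis(methoxymethoxy)biphenyl | COCOc1cc(OC)cc(OCOC)c1-c1c(OCOC)cc(OC)cc1OCOC | intermediate
6 | 4,4'-dimethoxybiphenyl-2,2',6,6'-tetrol | COc1cc(O)c(c(O)c1)-c1c(O)cc(OC)cc1O | intermediate
7 | ethyl 4-methoxybenzoylacetate (ethyl 3-(4-methoxyphenyl)-3-oxopropanoate) | CCOC(=O)CC(=O)c1ccc(OC)cc1 | starting material
8 | 4-methoxybenzoylketene (3-(4-methoxyphenyl)-3-oxoprop-1-en-1-one) | COc1ccc(cc1)C(=O)C=C=O | intermediate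
9 | 3,3'-bis[3-(4-methoxyphenyl)-3-oxopropanoyl]-4,4'-dimethoxybiphenyl-2,2',6,6'-tetrol (bis-diketone) | COc1ccc(cc1)C(=O)CC(=O)c1c(OC)cc(O)c(c1O)-c1c(O)cc(OC)c(C(=O)CC(=O)c2ccc(OC)cc2)c1O | intermediate
10 | 5,5'',4',4'''-tetra-O-methylcupressuflavone (7,7''-dihydroxy-5,5''-dimethoxy-2,2''-bis(4-methoxyphenyl)-8,8''-bi-4H-chromen-4-one, racemic axis) | O=c1cc(-c2ccc(OC)cc2)oc2c(-c3c(O)cc(OC)c4c(=O)cc(-c5ccc(OC)cc5)oc34)c(O)cc(OC)c12 | intermediate
11 | cupressuflavone (8,8''-biapigenin; 5,5'',7,7''-tetrahydroxy-2,2''-bis(4-hydroxyphenyl)-8,8''-bi-4H-chromen-4-one, racemic axis) | O=c1cc(-c2ccc(O)cc2)oc2c(-c3c(O)cc(O)c4c(=O)cc(-c5ccc(O)cc5)oc34)c(O)cc(O)c12 | target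

Total step count: 5. Longest linear sequence: 5 steps (1 → 3 → 5 → 6 → 10 → 11).

Steps most likely to fail

Step 4. The twofold annulation may stop after one half, and the hot melt may dehydrate the two hydroxyls that face each other across the axis to a dibenzofuran. Acylation may also stay at oxygen, or the ketene may be lost to self-condensation. The fallback builds ring C stepwise and sets out from 6. Twofold Friedel–Crafts C-acetylation (Ac2O, BF3·OEt2, 70 °C) should place one acetyl group on each ring, since the first one deactivates its own ring, and give 3,3'-diacetyl-4,4'-dimethoxybiphenyl-2,2',6,6'-tetrol F1. Its polyanion, formed with excess LiN(SiMe3)2 in THF at −78 °C, should be C-aroylated at both methyl ketone enolates by 4-methoxybenzoyl chloride, a known Baker–Venkataraman-type route from unprotected polyhydroxyacetophenones to flavone diketones. This comes back to the route at bis-diketone 9, now isolated, which catalytic H2SO4 in AcOH at 95 °C should cyclodehydrate to 10.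

Step 2. The aryllithium may be protonated or chlorinated instead of coupled, reductive elimination to a tetra-ortho-substituted biaryl may be slow, and metalation may partly occur at the site between a methoxy and a methoxymethoxy group. The fallback replaces oxidative coupling of the organometallic by reductive coupling of a halide and sets out from 3. The same lithiation followed by an I2 quench should give 2-iodo-5-methoxy-1,3-bis(methoxymethoxy)benzene F2, which can be freed from any regioisomer at this stage. Classical Ullmann homocoupling with activated Cu powder in DMF at 150 °C, which tolerates two ortho alkoxy groups and neutral acetals, comes back to the route at 5.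

Step 5. Cleavage may stall at the two anisyl ethers, or boron chelates may hold back partly demethylated material. The fallback splits the deprotection into two chemoselective stages with different mechanisms and sets out from 10. BCl3 in CH2Cl2 at 0 °C should remove only the chelation-activated methyl groups at O5 and O5'' and give tetrol F3. A pyridinium chloride melt at 190 °C, in which chloride demethylates the protonated anisyl ethers, then comes back to the route at 11.

Further compounds
F1 | step 4 | 3,3'-diacetyl-4,4'-dimethoxybiphenyl-2,2',6,6'-tetrol | CC(=O)c1c(OC)cc(O)c(c1O)-c1c(O)cc(OC)c(C(C)=O)c1O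
F2 | step 2 | 2-iodo-5-methoxy-1,3-bis(methoxymethoxy)benzene | COCOc1cc(OC)cc(OCOC)c1I
F3 | step 5 | tetrol | O=c1cc(-c2ccc(OC)cc2)oc2c(-c3c(O)cc(O)c4c(=O)cc(-c5ccc(OC)cc5)oc34)c(O)cc(O)c12
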